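**Assumption:** Diplotrin B is the flavonol 3′-hydroxy-3,4′,7,8-tetramethoxyflavone. It has no stereocenters, so the only stereochemical issue is E-alkene geometry in the chalcone. Simple bases, solvents and catalysts are not numbered.

## Retrosynthesis
1. The last step is removal of a benzyl group from the 3′-OH of the B ring. It is protected throughout so the 3-OH can be methylated selectively.
2. The 3-OMe comes from methylating a flavonol 3-OH.
3. The flavonol (pyranone ring C) forms from a 2′-hydroxychalcone by Algar–Flynn–Oyamada (AFO) oxidative cyclization.
4. The chalcone comes from Claisen–Schmidt condensation of 2′-hydroxy-3′,4′-dimethoxyacetophenone (**1**) with 3-benzyloxy-4-methoxybenzaldehyde (**2**). Compound **2** is the benzyl ether of isovanillin and is commercially available.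

## Forward route

**Step 1**
Reactants: **1** 1-(2-hydroxy-3,4-dimethoxyphenyl)ethan-1-one; **2** 3-(benzyloxy)-4-methoxybenzaldehyde
Product: **3** (E)-3-[3-(benzyloxy)-4-methoxyphenyl]-1-(2-hydroxy-3,4-dimethoxyphenyl)prop-2-en-1-one (2′-hydroxychalcone)
Conditions: NaOH (aq), EtOH, rt, 24 h
Reagents that add atoms: none (water is lost)
Why: Claisen–Schmidt (base-mediated aldol condensation) of the ketone enolate with a non-enolizable aldehyde, followed by dehydration, gives the conjugated chalcone. The thermodynamically favoured E-alkene forms, and the benzyl ether and methyl ethers are base-stable.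

**Step 2**
Reactants: **3** chalcone
Product: **4** 2-[3-(benzyloxy)-4-methoxyphenyl]-3-hydroxy-7,8-dimethoxy-4H-chromen-4-one
Conditions: 30% H2O2, 2 M NaOH (aq), MeOH, 0 °C to rt, 12 h
Reagents that add atoms: hydrogen peroxide, OO (one O ends up in the 3-OH)
Why: Algar–Flynn–Oyamada reaction. Nucleophilic epoxidation of the enone is followed by phenoxide opening of the epoxide (6-endo), which forms ring C with the 3-OH, and then oxidation to the flavonol. No stereocenter remains, because C2=C3 is aromatized in the product.

**Step 3**
Reactants: **4** flavonol
Product: **5** 2-[3-(benzyloxy)-4-methoxyphenyl]-3,7,8-trimethoxy-4H-chromen-4-one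
Conditions: MeI (3 equiv), K2CO3, acetone, reflux, 6 h
Reagents that add atoms: methyl iodide, CI
Why: The 3-OH is the only free, acidic phenol, so Williamson O-methylation on the phenoxide is chemoselective. Bn, aryl OMe and the pyranone are unaffected.

**Step 4**
Reactants: **5** benzyl-protected flavone
Product: **6** diplotrin B, 3′-hydroxy-3,4′,7,8-tetramethoxyflavone
Conditions: H2 (1 atm), 10% Pd/C, EtOAc/MeOH, rt, 2–4 h
Reagents that add atoms: none (H2 adds only hydrogen)
Why: Catalytic hydrogenolysis cleaves the benzylic C–O bond of the aryl benzyl ether and releases toluene. The aryl methyl ethers and the electron-poor, aromatic-like flavone C2=C3 survive short reaction times at 1 atm.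

## Compound list
1 | 1-(2-hydroxy-3,4-dimethoxyphenyl)ethan-1-one | CC(=O)c1ccc(OC)c(OC)c1O | starting material
2 | 3-(benzyloxy)-4-methoxybenzaldehyde | COc1ccc(C=O)cc1OCc1ccccc1 | starting material
3 | (E)-2′-hydroxychalcone, 3-benzyloxy-4-methoxy on the B ring, 3′,4′-dimethoxy on the A ring | COc1ccc(/C=C/C(=O)c2ccc(OC)c(OC)c2O)cc1OCc1ccccc1 | intermediate
4 | 3-hydroxy-flavone (flavonol) with 3′-OBn, 4′-OMe, 7-OMe, 8-OMe | COc1ccc(-c2oc3c(OC)c(OC)ccc3c(=O)c2O)cc1OCc1ccccc1 | intermediate
5 | 3-methoxy analogue of 4 (3,4′,7,8-tetramethoxy-3′-benzyloxyflavone) | COc1ccc(-c2oc3c(OC)c(OC)ccc3c(=O)c2OC)cc1OCc1ccccc1 | intermediate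
6 | diplotrin B (achiral) | COc1ccc(-c2oc3c(OC)c(OC)ccc3c(=O)c2OC)cc1O | target

## Totals
Total steps: 4. Longest linear sequence: 4. Compound **2** is bought; it is made in one step from isovanillin, BnBr and K2CO3 if needed.

## Three steps most likely to fail
1. **Step 2 (AFO).** Aurone formation, oxidative cleavage or low yields are common with electron-rich chalcones.
   Fallback: change the route to an Allan–Robinson or Baker–Venkataraman sequence. Acylate 2-hydroxy-3,4-dimethoxy-ω-methoxyacetophenone with 3-benzyloxy-4-methoxybenzoyl chloride, rearrange with KOH/pyridine, and cyclize with acid. This gives the 3-methoxyflavone **5** directly and skips Steps 1–3.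
2. **Step 1 (Claisen–Schmidt).** The free, ionized 2′-phenol slows enolate formation, and the chalcone can cyclize to a flavanone.
   Fallback: protect the 2′-OH of **1** as a MOM ether, run the aldol condensation, then remove the MOM group with HCl/MeOH before the AFO step.
3. **Step 4 (hydrogenolysis).** The flavone C2=C3 or the carbonyl may be partly reduced, or debenzylation may stall.
   Fallback: use the MOM ether of isovanillin in place of **2**, carry it through Steps 1–3, and remove it in the last step with HCl/MeOH. This avoids any hydrogenation.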